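A direct plan would build the ring from a 3-substituted furan: the formylfuran tiglate A1 would take up an isobutenylzinc reagent under amino-alcohol catalysis and, after acetylation in the flask, give furyl acetate A2, and NBS in wet acetone would open the furan to the (Z)-ene-dione aldehyde A3.
A Lewis-acid carbonyl-ene reaction of A3 would close the ring to hydroxy enone A4, Mitsunobu esterification with tiglic acid would invert the new carbinol to give the isopropenyl bis-tiglate A5, and hydrogenation of the isopropenyl group would finish.
Its weakest steps would be: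
– the ring closure by intramolecular carbonyl-ene reaction: it has no close precedent on a crude, isomerisation-prone ene-dione, must set two stereocentres from one, and gives a 4-hydroxy enone one dehydration away from a phenol;
– the C3 carbinol: the closure would set it trans to the C4 substituent, so it must be corrected afterwards by SN2 inversion of a hindered allylic alcohol;
– the oxidative furan opening (electrophilic bromine beside an electron-rich trisubstituted olefin) and the last-step hydrogenation, which must pick one of four C=C bonds on the finished molecule.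

**Retrosynthetic overview of the new route**
Ring numbering: C1 (bears C7H2–O), C2 (=CH), C3 (O-tigloyl), C4 (isopropyl), C5 (OAc), C6 (C=O).
The ring is cut at C4–C5 and C1=C2: C6, C1 and C5 are the ketone, methyl and methylene carbons of tert-butyl acetoacetate, and C2, C3, C4 with the isopropyl group are (E)-4-methylpent-2-enal, so the only ring is closed from two achiral, commercial chains.
One chiral secondary amine does both asymmetric events in one flask: iminium-mediated Michael addition sets C4, then enamine α-acyloxylation with bis-tigloyl peroxide forms the C3–O bond as the finished tiglate, cis to the isopropyl group because carbon and oxygen enter from the same open face; acid then closes the ring by aldol condensation.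
C7 follows by a Morita–Baylis–Hillman reaction and esterification, and the C5 acetate goes in last, trans to the isopropyl group, with manganese triacetate.
Hence no furan opening or ene closure, no carbinol inversion (C3–O is made with its final configuration) and no selective hydrogenation (the isopropyl group comes with the enal).

Key step: step 2

Assumption: the (R)-configured silyl prolinol ether is taken to leave open the enal face that leads to the (4S) centre; if the sense is the reverse, its enantiomer is used and nothing else changes.

Step 1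
Reactants: 1 tiglic acid, (E)-2-methylbut-2-enoic acid (two molecules per molecule of 2)
Product: 2 bis[(E)-2-methylbut-2-enoyl] peroxide
Conditions: 1 (2.0 equiv), urea–hydrogen peroxide adduct (1.0 equiv), N,N'-dicyclohexylcarbodiimide (2.1 equiv), CH2Cl2, 0 °C, dark; filter, wash, exchange into toluene and titrate; keep in solution, never concentrate to dryness
Reagents that add atoms: hydrogen peroxide, OO; tiglic acid (second molecule), C/C=C(\C)C(=O)O
Why: Carbodiimide-mediated double acylation of hydrogen peroxide, in which one molecule of 1 gives the peracid and a second molecule of 1 acylates it, should give the symmetrical diacyl peroxide under neutral conditions, so the enoyl C=C bonds are not exposed to alkaline peroxide; no stereocentre is formed.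

Step 2
Reactants: 3 tert-butyl 3-oxobutanoate; 4 (E)-4-methylpent-2-enal; 2 bis[(E)-2-methylbut-2-enoyl] peroxide
Product: 7 (1S,6S)-4-oxo-6-(propan-2-yl)cyclohex-2-en-1-yl (2E)-2-methylbut-2-enoate, via Michael aldehyde 5 (not isolated), via α-tigloyloxy aldehyde 6 (not isolated)
Conditions: 3 (1.2 equiv), 4 (1.0 equiv), (R)-2-[diphenyl(trimethylsilyloxy)methyl]pyrrolidine (10 mol%), PhCO2H (10 mol%), toluene, 0 °C → rt; then 2 (1.3 equiv, toluene solution), 2,6-di-tert-butyl-4-methylphenol (5 mol%), 0 °C; then p-TsOH·H2O (20 mol%), 50–60 °C, short reaction time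
Reagents that add atoms: none
Why: Proposed new method: the amine condenses with enal 4 to an (E)-iminium ion to which the enol of 3 adds at C4 on the face not covered by the diphenyl(silyloxy)methyl group (sets C4); the enamine of aldehyde 5 with the same amine then attacks the O–O bond of 2 through C3 on that same open face (sets C3), so that C5 and oxygen are delivered syn across the former (E)-C3=C4 bond, which places O–C3 and the isopropyl group cis on the ring to be formed; acid finally cleaves the tert-butyl ester, the β-keto acid loses CO2, and the methyl ketone closes the only ring by 6-(enolexo)-exo-trig aldol addition of C1 to the aldehyde carbon C2 followed by dehydration. The closest known reaction types are the diarylprolinol-silyl-ether-catalysed Michael addition of tert-butyl acetoacetate to enals with acid-mediated annulation to 5-substituted cyclohex-2-enones, the enamine-catalysed α-benzoyloxylation of aldehydes with dibenzoyl peroxide, and iminium–enamine cascades in which one amine sets the β- and then the α-centre; new are the alkenoyl peroxide and the interception of the Michael aldehyde before ring closure. The step needs catalyst control at C3 against the Felkin preference of 5 (secured by the single, strongly shielding amine used for both events), acyloxylation at the aldehyde α-carbon and not at the ketoester methine (only the aldehyde forms an enamine), and ring closure of 6 before C3 can epimerise (the acid stage is kept mild and short).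

Step 3
Reactants: 7 (1S,6S)-4-oxo-6-(propan-2-yl)cyclohex-2-en-1-yl (2E)-2-methylbut-2-enoate
Product: 8 (1R,6S)-3-(hydroxymethyl)-4-oxo-6-(propan-2-yl)cyclohex-2-en-1-yl (2E)-2-methylbut-2-enoate
Conditions: formalin (37% aq., 3 equiv), 4-(dimethylamino)pyridine (20 mol%), THF/H2O 1:1, rt
Reagents that add atoms: formaldehyde, C=O
Why: Morita–Baylis–Hillman reaction, in which reversible conjugate addition of the pyridine base at C2 gives an ammonium enolate that adds through C1 to formaldehyde before the base is expelled and the C1=C2 enone is restored; no stereocentre is formed, and the descriptor at the carbinol carbon changes only because the CIP priorities change.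

Step 4
Reactants: 8 (1R,6S)-3-(hydroxymethyl)-4-oxo-6-(propan-2-yl)cyclohex-2-en-1-yl (2E)-2-methylbut-2-enoate; 1 tiglic acid
Product: 9 [(3R,4S)-3-[(E)-2-methylbut-2-enoyloxy]-6-oxo-4-(propan-2-yl)cyclohex-1-en-1-yl]methyl (E)-2-methylbut-2-enoate
Conditions: 1 (1.2 equiv), N,N'-dicyclohexylcarbodiimide (1.2 equiv), 4-(dimethylamino)pyridine (10 mol%), CH2Cl2, 0 °C → rt
Reagents that add atoms: none
Why: Steglich esterification of the unhindered primary allylic alcohol through the acylpyridinium ion should be fast and neutral enough to leave the C3 ester and the enone untouched; no stereocentre is involved.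

Step 5
Reactants: 9 [(3R,4S)-3-[(E)-2-methylbut-2-enoyloxy]-6-oxo-4-(propan-2-yl)cyclohex-1-en-1-yl]methyl (E)-2-methylbut-2-enoate
Product: 10 [(3S,4S,5R)-5-acetoxy-3-[(E)-2-methylbut-2-enoyloxy]-6-oxo-4-(propan-2-yl)cyclohex-1-en-1-yl]methyl (E)-2-methylbut-2-enoate (CNP0218511.1)
Conditions: Mn(OAc)3·2H2O (3 equiv, trivalent manganese), benzene, reflux with water separation
Reagents that add atoms: manganese triacetate, CC(=O)O[Mn](OC(C)=O)OC(C)=O
Why: α′-Acetoxylation of an enone by manganese triacetate (the manganese enolate can form only towards C5, and acetate is transferred to the resulting α-keto radical), a reaction type known for carvone-like 2,5-disubstituted cyclohexenones; the acetate should enter anti to the neighbouring isopropyl group and the α-acetoxy ketone can equilibrate to the same trans isomer, which sets C5.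

**Compound list**
1 | tiglic acid, (E)-2-methylbut-2-enoic acid | C/C=C(\C)C(=O)O | starting material
2 | bis[(E)-2-methylbut-2-enoyl] peroxide | C/C=C(\C)C(=O)OOC(=O)/C(C)=C/C | intermediate
3 | tert-butyl 3-oxobutanoate | CC(=O)CC(=O)OC(C)(C)C | starting material
4 | (E)-4-methylpent-2-enal | CC(C)/C=C/C=O | starting material
5 | tert-butyl (3R)-2-acetyl-5-oxo-3-(propan-2-yl)pentanoate (both C2 epimers; formed in the flask) | O=CC[C@H](C(C)C)C(C(C)=O)C(=O)OC(C)(C)C | intermediate
6 | tert-butyl (3R,4R)-2-acetyl-4-[(E)-2-methylbut-2-enoyloxy]-5-oxo-3-(propan-2-yl)pentanoate (both C2 epimers; formed in the flask) | O=C[C@H](OC(=O)/C(C)=C/C)[C@H](C(C)C)C(C(C)=O)C(=O)OC(C)(C)C | intermediate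
7 | (1S,6S)-4-oxo-6-(propan-2-yl)cyclohex-2-en-1-yl (2E)-2-methylbut-2-enoate (ester oxygen and isopropyl cis) | O=C1C=C[C@H](OC(=O)/C(C)=C/C)[C@H](C(C)C)C1 | intermediate
8 | (1R,6S)-3-(hydroxymethyl)-4-oxo-6-(propan-2-yl)cyclohex-2-en-1-yl (2E)-2-methylbut-2-enoate | OCC1=C[C@H](OC(=O)/C(C)=C/C)[C@H](C(C)C)CC1=O | intermediate
9 | [(3R,4S)-3-[(E)-2-methylbut-2-enoyloxy]-6-oxo-4-(propan-2-yl)cyclohex-1-en-1-yl]methyl (E)-2-methylbut-2-enoate | C/C=C(\C)C(=O)OCC1=C[C@H](OC(=O)/C(C)=C/C)[C@H](C(C)C)CC1=O | intermediate
10 | [(3S,4S,5R)-5-acetoxy-3-[(E)-2-methylbut-2-enoyloxy]-6-oxo-4-(propan-2-yl)cyclohex-1-en-1-yl]methyl (E)-2-methylbut-2-enoate | C/C=C(\C)C(=O)OCC1=C[C@H](OC(=O)/C(C)=C/C)[C@H](C(C)C)[C@@H](OC(C)=O)C1=O | target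

Total step count: 5. Longest linear sequence: 5 steps (1 → 2 → 7 → 8 → 9 → 10).

**Steps most likely to fail**

Step 2 (labelled as new). The enamine-mediated acyloxylation could lose catalyst control, because the substrate's own Felkin preference opposes it. The peroxide could also be used up by oxidation of the amine or by acyloxylation of the ketoester methine, and the α-acyloxy aldehyde could epimerise at C3 or eliminate during the acid stage. The fallback sets out from 3 and 4 and comes back at 7, using known chemistry throughout, at the price of three more steps and an inversion. The same amine-catalysed Michael addition without peroxide gives 5, and p-TsOH·H2O in toluene would then give (5S)-5-(propan-2-yl)cyclohex-2-en-1-one F1. Me3SiOTf and Et3N would convert it into the linear dienol ether trimethyl{[(5S)-5-(propan-2-yl)cyclohexa-1,3-dien-1-yl]oxy}silane F2. Dimethyldioxirane would oxidise C3 anti to the isopropyl group to (4R,5S)-4-hydroxy-5-(propan-2-yl)cyclohex-2-en-1-one F3. Mitsunobu esterification with 1 (PPh3, diisopropyl azodicarboxylate, toluene, 0 °C) would invert C3 and give 7.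

Step 5. Enolisation towards C5 could be slow, the α-keto radical could be trapped by a tiglate double bond, or the acetate could enter with poor facial selectivity. The fallback sets out from 9 and comes back at 10. Kinetic α′-deprotonation with internal silyl quench (LiN(SiMe3)2, Me3SiCl, THF, −78 °C) would give the cross-conjugated enol ether {(3R,4R)-3-[(E)-2-methylbut-2-enoyloxy]-4-(propan-2-yl)-6-[(trimethylsilyl)oxy]cyclohexa-1,5-dien-1-yl}methyl (E)-2-methylbut-2-enoate F5. Rubottom oxidation with dimethyldioxirane anti to the isopropyl group would give [(3S,4R,5R)-5-hydroxy-3-[(E)-2-methylbut-2-enoyloxy]-6-oxo-4-(propan-2-yl)cyclohex-1-en-1-yl]methyl (E)-2-methylbut-2-enoate F6, and acetylation (Ac2O, pyridine) would give 10.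

Step 3. Conjugate addition of the amine to the hindered C2 could be too slow, and prolonged contact with base could cause loss of the allylic tiglate and aromatisation. The fallback sets out from 7 and comes back at 8. α-Iodination (I2, pyridine, CH2Cl2) would give (1R,6S)-3-iodo-4-oxo-6-(propan-2-yl)cyclohex-2-en-1-yl (2E)-2-methylbut-2-enoate F4. Stille coupling with (tributylstannyl)methanol (Pd(PPh3)4, zerovalent palladium, dioxane, 80 °C) would give 8 without any base.

**Further compounds**
F1 | step 2 | (5S)-5-(propan-2-yl)cyclohex-2-en-1-one | O=C1C=CC[C@H](C(C)C)C1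
F2 | step 2 | trimethyl{[(5S)-5-(propan-2-yl)cyclohexa-1,3-dien-1-yl]oxy}silane | C[Si](C)(C)OC1=CC=C[C@H](C(C)C)C1
F3 | step 2 | (4R,5S)-4-hydroxy-5-(propan-2-yl)cyclohex-2-en-1-one | O=C1C=C[C@@H](O)[C@H](C(C)C)C1
F4 | step 3 | (1R,6S)-3-iodo-4-oxo-6-(propan-2-yl)cyclohex-2-en-1-yl (2E)-2-methylbut-2-enoate | O=C1C(I)=C[C@H](OC(=O)/C(C)=C/C)[C@H](C(C)C)C1
F5 | step 5 | {(3R,4R)-3-[(E)-2-methylbut-2-enoyloxy]-4-(propan-2-yl)-6-[(trimethylsilyl)oxy]cyclohexa-1,5-dien-1-yl}methyl (E)-2-methylbut-2-enoate | C/C=C(\C)C(=O)OCC1=C[C@H](OC(=O)/C(C)=C/C)[C@H](C(C)C)C=C1O[Si](C)(C)C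
F6 | step 5 | [(3S,4R,5R)-5-hydroxy-3-[(E)-2-methylbut-2-enoyloxy]-6-oxo-4-(propan-2-yl)cyclohex-1-en-1-yl]methyl (E)-2-methylbut-2-enoate | C/C=C(\C)C(=O)OCC1=C[C@H](OC(=O)/C(C)=C/C)[C@H](C(C)C)[C@@H](O)C1=O
A1 | direct plan | (2-formylfuran-3-yl)methyl (E)-2-methylbut-2-enoate | C/C=C(\C)C(=O)OCc1ccoc1C=O
A2 | direct plan | [2-[(1R)-1-acetoxy-3-methylbut-2-en-1-yl]furan-3-yl]methyl (E)-2-methylbut-2-enoate | C/C=C(\C)C(=O)OCc1ccoc1[C@H](OC(C)=O)C=C(C)C
A3 | direct plan | (2Z)-2-[(2R)-2-acetoxy-4-methylpent-3-enoyl]-4-oxobut-2-en-1-yl (E)-2-methylbut-2-enoate | O=C/C=C(/COC(=O)/C(C)=C/C)C(=O)[C@H](OC(C)=O)C=C(C)C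
A4 | direct plan | [(3R,4S,5R)-5-acetoxy-3-hydroxy-6-oxo-4-(prop-1-en-2-yl)cyclohex-1-en-1-yl]methyl (E)-2-methylbut-2-enoate | C/C=C(\C)C(=O)OCC1=C[C@@H](O)[C@H](C(C)=C)[C@@H](OC(C)=O)C1=O
A5 | direct plan | [(3S,4S,5R)-5-acetoxy-3-[(E)-2-methylbut-2-enoyloxy]-6-oxo-4-(prop-1-en-2-yl)cyclohex-1-en-1-yl]methyl (E)-2-methylbut-2-enoate | C/C=C(\C)C(=O)OCC1=C[C@H](OC(=O)/C(C)=C/C)[C@H](C(C)=C)[C@@H](OC(C)=O)C1=O
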